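Stenosporic acid is cut at its depside ester into ring A, 2-hydroxy-4-methoxy-6-propylbenzoic acid, and ring B, benzyl 2,4-dihydroxy-6-pentylbenzoate. In ring B the carboxyl carbon C1 lies between oxygen-bearing C2 and pentyl-bearing C6. This contiguous C2–O / C1–CO2H / C6–pentyl triad is written in one flask by adding pentylmagnesium bromide and then CO2 across the triple bond of 3,5-dimethoxybenzyne: the methoxy group beside the aryne sends the alkyl to C6 and the metal, then the carboxyl, to C1. The aryne precursor is commercial 1-fluoro-3,5-dimethoxybenzene, lithiated between fluorine and methoxy. Ring A comes from 2,4-dimethoxy-6-methylbenzoic acid by lateral lithiation and ethylation.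

Key step: step 1

Remark: the target has no stereocentre; 2,4-dimethoxy-6-methylbenzoic acid is taken as a purchasable building block; halomagnesium and lithium carboxylates and boron aryloxides present before aqueous work-up are treated as salt forms of the step products and are not numbered separately.

Step 1
Reactants: 1 1-fluoro-3,5-dimethoxybenzene; 2 pentylmagnesium bromide; 3 carbon dioxide
Product: 7 2,4-dimethoxy-6-pentylbenzoic acid, via 2-fluoro-4,6-dimethoxyphenyllithium 4 (not isolated), via 3,5-dimethoxybenzyne 5 (not isolated), via 2,4-dimethoxy-6-pentylphenylmagnesium bromide 6 (not isolated)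
Conditions: s-BuLi, THF, −78 °C; then 2 (excess), −78 °C → rt; then CO2 (g), −40 °C → rt; aq. HCl
Reagents that add atoms: none
Why: sec-Butyllithium should remove the ring proton that sits between fluorine and a methoxy group (directed ortho-metalation) to give 4, which on warming in the presence of 2 expels LiF and becomes aryne 5; the pentyl–magnesium bond then adds across the strained triple bond (carbomagnesiation) and the resulting arylmagnesium 6 is carboxylated by CO2. The closest known reaction type is the addition of organolithium or Grignard reagents to 3-alkoxyarynes made from 3-haloanisoles, followed by electrophilic trapping of the 2-metallated arene. No ring is closed and no stereocentre is created. Two regioselectivities are needed: metalation at the F/OMe-flanked carbon rather than between the two methoxy groups, which the stronger ortho-acidifying effect of fluorine and the symmetry of 1 (both such sites are equivalent) should secure; and attack of pentyl at the aryne carbon remote from the neighbouring methoxy group, which the inductive pull of that oxygen secures by distorting the aryne and by placing the developing carbanion next to oxygen, where magnesium is also chelated. CO2 reacts only at the carbon–magnesium bond, so the carboxyl ends up between methoxy and pentyl.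

Step 2
Reactants: 7 2,4-dimethoxy-6-pentylbenzoic acid
Product: 8 2,4-dihydroxy-6-pentylbenzoic acid (olivetolic acid)
Conditions: BBr3 (excess), CH2Cl2, −78 °C → rt; ice-water quench, cold work-up
Reagents that add atoms: none
Why: Boron tribromide aryl methyl ether cleavage (Lewis-acid complexation of each methoxy oxygen, then SN2 attack of bromide on methyl) should free both phenols, and the cold quench is meant to keep the electron-rich salicylic acid from decarboxylating.

Step 3
Reactants: 8 2,4-dihydroxy-6-pentylbenzoic acid
Product: 9 benzyl 2,4-dihydroxy-6-pentylbenzoate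
Conditions: BnBr, KHCO3, DMF, rt
Reagents that add atoms: benzyl bromide, BrCc1ccccc1
Why: Carboxylate O-alkylation (SN2 esterification) should be selective because bicarbonate deprotonates only the carboxylic acid, so both phenols stay free.

Step 4
Reactants: 10 2,4-dimethoxy-6-methylbenzoic acid
Product: 12 2,4-dimethoxy-6-propylbenzoic acid, via lithium 2-(lithiomethyl)-4,6-dimethoxybenzoate 11 (not isolated)
Conditions: LiN(i-Pr)2 (2.2 equiv), THF, −78 °C → 0 °C; then EtI, −78 °C → rt; aq. HCl
Reagents that add atoms: iodoethane, CCI
Why: Lateral (benzylic) lithiation of an ortho-toluic acid followed by SN2 alkylation should work because the amide base first forms the lithium carboxylate and then deprotonates the ortho methyl group, whose carbanion is stabilised by conjugation with and chelation to the carboxylate, and this carbanion is ethylated at carbon by iodoethane, turning methyl into propyl.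

Step 5
Reactants: 12 2,4-dimethoxy-6-propylbenzoic acid
Product: 13 2-hydroxy-4-methoxy-6-propylbenzoic acid (divaricatinic acid)
Conditions: BCl3, CH2Cl2, −78 °C → 0 °C; then H2O
Reagents that add atoms: none
Why: Chelation-controlled boron trichloride demethylation should remove only the ortho methyl, because boron bridges the carboxyl oxygen and the ortho methoxy oxygen in a six-membered chelate while the para methoxy group is not activated.

Step 6
Reactants: 13 2-hydroxy-4-methoxy-6-propylbenzoic acid; 9 benzyl 2,4-dihydroxy-6-pentylbenzoate
Product: 15 benzyl 2-hydroxy-4-[(2-hydroxy-4-methoxy-6-propylbenzoyl)oxy]-6-pentylbenzoate, via acyl trifluoroacetate 14 (not isolated)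
Conditions: (CF3CO)2O, toluene, 0 °C → rt; aq. NaHCO3 wash
Reagents that add atoms: none
Why: Mixed-anhydride esterification (the trifluoroacetic anhydride method for depsides) should let acyl trifluoroacetate 14 acylate the free 4-hydroxyl of 9, while the 2-hydroxyls of both partners are held in hydrogen bonds to their ortho carbonyl groups and stay unreactive.

Step 7
Reactants: 15 benzyl 2-hydroxy-4-[(2-hydroxy-4-methoxy-6-propylbenzoyl)oxy]-6-pentylbenzoate
Product: 16 stenosporic acid
Conditions: H2 (1 atm), 10% Pd/C, EtOAc, rt
Reagents that add atoms: none
Why: Catalytic hydrogenolysis of the benzyl ester should cleave only the benzylic C–O bond and leave the aryl ester linkage, the phenols and the methyl ether intact.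

Compound list
1 | 1-fluoro-3,5-dimethoxybenzene | COc1cc(F)cc(OC)c1 | starting material
2 | pentylmagnesium bromide | CCCCC[Mg]Br | starting material
3 | carbon dioxide | O=C=O | starting material
4 | (2-fluoro-4,6-dimethoxyphenyl)lithium (formed in the flask) | [Li]c1c(F)cc(OC)cc1OC | intermediate
5 | 3,5-dimethoxybenzyne, i.e. 1,2-didehydro-3,5-dimethoxybenzene (formed in the flask) | COC1=CC(OC)=CC#C1 | intermediate
6 | (2,4-dimethoxy-6-pentylphenyl)magnesium bromide (formed in the flask) | CCCCCc1cc(OC)cc(OC)c1[Mg]Br | intermediate
7 | 2,4-dimethoxy-6-pentylbenzoic acid | CCCCCc1cc(OC)cc(OC)c1C(=O)O | intermediate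
8 | 2,4-dihydroxy-6-pentylbenzoic acid (olivetolic acid) | CCCCCc1cc(O)cc(O)c1C(=O)O | intermediate
9 | benzyl 2,4-dihydroxy-6-pentylbenzoate | CCCCCc1cc(O)cc(O)c1C(=O)OCc1ccccc1 | intermediate
10 | 2,4-dimethoxy-6-methylbenzoic acid | Cc1cc(OC)cc(OC)c1C(=O)O | starting material
11 | lithium 2-(lithiomethyl)-4,6-dimethoxybenzoate (formed in the flask) | [Li]Cc1cc(OC)cc(OC)c1C(=O)O[Li] | intermediate
12 | 2,4-dimethoxy-6-propylbenzoic acid | CCCc1cc(OC)cc(OC)c1C(=O)O | intermediate
13 | 2-hydroxy-4-methoxy-6-propylbenzoic acid (divaricatinic acid) | CCCc1cc(OC)cc(O)c1C(=O)O | intermediate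
14 | 2-hydroxy-4-methoxy-6-propylbenzoic trifluoroacetic anhydride (formed in the flask) | CCCc1cc(OC)cc(O)c1C(=O)OC(=O)C(F)(F)F | intermediate
15 | benzyl 2-hydroxy-4-[(2-hydroxy-4-methoxy-6-propylbenzoyl)oxy]-6-pentylbenzoate | CCCCCc1cc(OC(=O)c2c(O)cc(OC)cc2CCC)cc(O)c1C(=O)OCc1ccccc1 | intermediate
16 | stenosporic acid, 2-hydroxy-4-[(2-hydroxy-4-methoxy-6-propylbenzoyl)oxy]-6-pentylbenzoic acid | CCCCCc1cc(OC(=O)c2c(O)cc(OC)cc2CCC)cc(O)c1C(=O)O | target

Total step count: 7
Longest linear sequence: 5 steps (steps 1, 2, 3, 6, 7 from compound 1); the ring A branch (steps 4, 5) joins at step 6.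

Steps most likely to fail

1. Step 1. Three things may go wrong.
- Metalation may occur between the two methoxy groups, giving an aryllithium that cannot eliminate and is merely carboxylated.
- The aryne may be consumed by the aryllithium or by residual sec-butyllithium instead of by the Grignard reagent.
- The hindered arylmagnesium may be carboxylated incompletely.

The fallback avoids the aryne and sets out from 2. Kumada coupling of 2 with commercial 1-bromo-3,5-dimethoxybenzene (Pd(dppf)Cl2 cat., THF, reflux) should give 1,3-dimethoxy-5-pentylbenzene F1. Vilsmeier–Haack formylation (POCl3, DMF, then aq. NaOAc), para to one methoxy group and ortho to the other, should give 2,4-dimethoxy-6-pentylbenzaldehyde F2. Pinnick oxidation (NaClO2, NaH2PO4, 2-methyl-2-butene, t-BuOH/H2O) comes back to the route at 7.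

2. Step 2. Protodecarboxylation of the electron-rich salicylic acid may set in under the acidic ether-cleavage and quench conditions, and cleavage of the non-chelated 4-methoxy group may stop short. The fallback gives up the carboxyl on purpose and puts it back under conditions the resorcylic acid is known to tolerate; it sets out from 7. Heating with 48% aq. HBr in AcOH should cleave both methyl ethers and protodecarboxylate the acid to 5-pentylbenzene-1,3-diol (olivetol) F3. Ortho-carboxylation with methoxymagnesium methyl carbonate, MeOMgOCO2Me (DMF, 120 °C; cold dilute HCl work-up), is a Kolbe–Schmitt-type reaction steered by magnesium chelation to the phenoxide. It should place the carboxyl next to one hydroxyl and para to the other, and comes back to the route at 8.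

3. Step 6. Hydroxy acid 13 may self-condense through its own phenol, acyl or trifluoroacetyl transfer may go to the wrong hydroxyl of 9, and acyl transfer from the doubly ortho-substituted acyl group may be slow. The fallback keeps the ring A ortho oxygen methylated through the coupling and sets out from 12, with 9 as partner. Oxalyl chloride with catalytic DMF in CH2Cl2 should give 2,4-dimethoxy-6-propylbenzoyl chloride F4. Acylation of the non-chelated 4-hydroxyl of 9 (pyridine, CH2Cl2, 0 °C → rt) should give benzyl 4-[(2,4-dimethoxy-6-propylbenzoyl)oxy]-2-hydroxy-6-pentylbenzoate F5. BCl3 (CH2Cl2, −78 °C → rt) should then remove the methyl ether chelated to the depside carbonyl together with the benzyl ester, coming back to the route at 16 (steps 5 and 7 are then not needed).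

Further compounds
F1 | step 1 | 1,3-dimethoxy-5-pentylbenzene | CCCCCc1cc(OC)cc(OC)c1
F2 | step 1 | 2,4-dimethoxy-6-pentylbenzaldehyde | CCCCCc1cc(OC)cc(OC)c1C=O
F3 | step 2 | 5-pentylbenzene-1,3-diol (olivetol) | CCCCCc1cc(O)cc(O)c1
F4 | step 6 | 2,4-dimethoxy-6-propylbenzoyl chloride | CCCc1cc(OC)cc(OC)c1C(Cl)=O
F5 | step 6 | benzyl 4-[(2,4-dimethoxy-6-propylbenzoyl)oxy]-2-hydroxy-6-pentylbenzoate | CCCCCc1cc(OC(=O)c2c(OC)cc(OC)cc2CCC)cc(O)c1C(=O)OCc1ccccc1
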